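**Remark on the chemistry:** flavan numbering (C2, C3, C4, C4a, C5–C8, C8a, primes for the 2‑aryl ring) is used for every unit, and β is the face opposite to the C2 aryl group and the C3 oxygen of an epicatechin‑type unit. For the three‑carbon chain of compounds 11–13 and 19, C1 is the carbon next to the 4‑benzyloxyphenyl ring. (−)‑Epicatechin, phloroglucinol and 4'‑(benzyloxy)acetophenone are taken as the purchased materials.

## The problem

The target 21 is epicatechin‑(4β→6)‑epiafzelechin‑(4β→8)‑epicatechin‑(4β→6)‑epicatechin (units B, A, C, D along the chain); two of its three interflavan bonds end at C6, against the preference of a 5,7‑dioxygenated ring A to react at C8. It has eleven stereocentres. C2 and C3 of units B, C and D are those of (−)‑epicatechin, and C4 of B and of C follows from them, because a nucleophile adds to a flavan‑4‑yl cation trans to the C3 oxygen. Unit A is an epiafzelechin (4‑hydroxyphenyl at C2, 2,3‑cis, 3,4‑trans) substituted at both C6 and C4; it is not a practical starting material, and inserting it by cation coupling would raise two regiochemical questions at once. Its C3 centre can steer C4, but C2, cis to the C3 oxygen, has to be set on its own. The interflavan bonds are diarylmethines flanked by phloroglucinol‑type rings and are cleaved or scrambled by acid, and the free catechols oxidise in base and air, so all phenols must stay masked until a last neutral step. The feature that opens the route is that C4 of unit A is a diarylmethine between C8 of unit C and C4a of its own ring A; C4a is one of two carbons ortho to O1 that become equivalent once unit B sits at C6, para to O1, so an O1–C2 aryl ether carrying a C3–C4 oxirane can close ring C of unit A through one C4–C4a bond without regiochemical choice. The price is that the oxirane carbon C4 is benzylic to a 2,4,6‑trioxygenated ring and opens easily, whether asked to or not.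

## Retrosynthesis

**21 from 20.** Eighteen O–benzyl bonds and the C8–Br bond of unit D are cut together. Benzyl ethers are chosen over silyl or acyl groups because one neutral hydrogenolysis removes them and the blocking bromine, whereas fluoride or base would act on a free polyphenol. The forward step must leave the benzylic C2–O1 bonds and the interflavan bonds alone.

**20 from 19 (key disconnection).** The C4–C4a bond of unit A is cut, which opens ring C and removes the C4 stereocentre. The neighbouring cut, C4(A)–C8(C) by cation coupling of two dimers, would need an epiafzelechin C4 electrophile and a C8/C6 choice on unit C. Cutting O1–C2 last is held in reserve. Precursor 19 is an acyclic aryl ether of an epoxy alcohol. The forward reaction must open the oxirane at C4 only, with inversion, in the 6‑endo mode.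

**19 from 13 and 18.** The O1–C2 ether bond is cut. This divides the molecule into two dimer‑sized halves, epoxy alcohol 13 (carrying units C and D) and phenol 18 (carrying unit B). A Mitsunobu reaction is asked to invert C2, so that the erythro alcohol 13 gives the threo ether and hence the 2,3‑cis unit A.

**13 from 12 from 11.** The carbinol is traced to ketone 12 and the oxirane to enone 11. The reverse order (oxazaborolidine reduction, then Ti(OiPr)4–tartrate epoxidation of the allylic alcohol) was weighed and set aside as the first choice. It would place a 2,4,6‑trioxygenated styrene oxide beside a Lewis‑acidic titanium alkoxide and free alcohols. The oxirane is instead made under basic conditions by catalyst‑controlled nucleophilic epoxidation, and the carbinol by chelation‑controlled reduction. One catalyst thus sets C3, and C3 sets C2.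

**11 from 9 and 10.** The Cα=Cβ bond (future C3–C4 of unit A) is cut by a crossed aldol condensation. Because the aldehyde carbon of 9 is already on C8 of unit C, the A–C junction is fixed as 4→8 by construction, not by selectivity.

**9 from 7 from 5 and 6.** The formyl group is traced to an iodine, and the C4(C)–C6(D) bond to a cation coupling. Bromine on C8 of 6 leaves C6 as the only nucleophilic carbon. Iodine on C8 of 5 lowers the nucleophilicity of the electrophile's own ring A and can be exchanged for magnesium without touching the bromine. An uncapped electrophile would alkylate itself at C8 faster than it finds the hindered C6 of 6.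

**18 from 17, 16, 15, from 4 and 14.** The C4(B)–aryl bond is cut back to phloroglucinol 14. 3,5‑Bis(benzyloxy)phenol would be attacked ortho to its hydroxyl (the C8‑like position), which after ring closure would give a 4→8 B–A junction. Phloroglucinol has three identical carbons, and the oxygen para to the flavanyl group is then singled out by its low hindrance (silylate, benzylate, desilylate). This costs three protecting‑group steps and buys certainty at the C–C bond.

**4, 5 and 6 from 3 from 2 from 1.** All three epicatechin units come from (−)‑epicatechin 1 through pentabenzyl ether 3; C4 is activated oxidatively (4) and the halogens are placed on C8 (5, 6).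

## Roads not taken

**Alternative 1:** The cut is C4a–C5 of ring A of unit D. The forward key step heats a dioxinone tethered to a dihydropyran enol ether; cycloreversion gives an acylketene whose C5 bonds to C4a, and enolisation aromatises the ring to A1, the octabenzyl C–D dimer with free O5 and O7 on unit D. Merits: the 4→6 connectivity is written into the chain, no halogen blocking and no cation coupling are needed, and the conditions are neutral. Weak points: unit C must hang through C4 on a carbon between two carbonyls, where ionisation to a flavan‑4‑yl cation and a stabilised enolate threatens the C4 centre. The C2/C3 centres of unit D must be built although epicatechin supplies them. A1 then needs benzylation, and C8 of its unit D is unblocked. Comparison: for the C–D bond alone this road is regiochemically cleaner than step 6, which needs two halogens and excess nucleophile. The chosen plan sets against it a six‑step access to the same dimer from epicatechin, and it spends its new ring construction on unit A, which Alternative 1 does not address.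

**Alternative 2:** The cut is C3=C4 of unit A as an alkene. Second‑generation Grubbs catalyst RuCl2(=CHPh)(PCy3)(H2IMes) closes an ortho‑vinyl aryl ether of a chiral allylic alcohol to the flav‑3‑ene A2, which already carries unit B. The C3 oxygen and the bond to C8 of unit C would then be added across the alkene by epoxidation and Lewis‑acid opening with the C–D dimer. Merits: the metathesis is neutral and reliable, C2 is set on a small fragment, the union is fully convergent, and no labile aryl oxirane is carried through two steps. Weak points: an oxidant approaches the chromene anti to the C2 aryl group, giving the 2,3‑trans (catechin‑type) series, so C3 would have to be inverted next to an acid‑labile C4 diarylmethine. The final union of two dimers must also choose C8 over C6 of unit C. Comparison: the ring closure of A2 is safer than step 16, and the convergence is better. The chosen plan sets against it that 2,3‑cis is made by design (catalyst‑set oxirane plus Mitsunobu inversion) and that the A–C regiochemistry is fixed by the position of an aldehyde.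

**Alternative 3:** The cuts are C4–C4a and O1–C2 of unit C, which is grown on unit D. A diarylprolinol silyl ether with benzoic acid turns an enal on C6 of 8‑bromo unit D into an iminium ion; an ortho carbon of a 3,5‑dioxygenated phenol adds to the β‑carbon and the phenol oxygen to the aldehyde carbon, giving lactol A3. Merits: C4 of unit C is set by a catalyst, the 4→6 connectivity is guaranteed by where the enal sits, and there is no flavan‑4‑yl cation and no self‑condensation. Weak points: A3 still lacks the C2 aryl ring and the C3 oxygen of unit C, so two more stereocentres must be built to recreate a unit that epicatechin delivers intact. The β‑carbon bears a 2,6‑dioxygenated aryl group and will react slowly. The catalyst must override the chiral unit D. Comparison: stereo‑ and regiocontrol at the C–D junction are better than in step 6. The chosen plan sets against it far fewer steps for units C and D, and it builds a ring in place only once, at unit A, where no natural unit can serve.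

Key step: step 16

## Route

Step 1
Reactants: 1 (−)-epicatechin
Product: 2 tetra-O-benzyl ether of 1 (5,7,3',4'-tetra-O-benzyl-(−)-epicatechin; 3-OH free)
Conditions: BnBr (4.4 equiv), K2CO3, DMF, 0 °C to rt
Reagents that add atoms: benzyl bromide, BrCc1ccccc1
Why: Williamson etherification of the four phenols under carbonate; the secondary C3 alcohol is not deprotonated and no stereocentre is touched.

Step 2
Reactants: 2 tetra-O-benzyl-(−)-epicatechin
Product: 3 penta-O-benzyl-(−)-epicatechin (3,5,7,3',4'-penta-O-benzyl; 2R,3R)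
Conditions: NaH, BnBr, Bu4NI (cat.), THF–DMF, 0 °C to rt
Reagents that add atoms: benzyl bromide, BrCc1ccccc1
Why: Williamson etherification of the C3 alkoxide; with all phenols already capped there is no quinone-methide path to C2 epimerisation.

Step 3
Reactants: 3 penta-O-benzyl-(−)-epicatechin
Product: 4 4β-(2-ethoxyethoxy)-penta-O-benzylepicatechin (2R,3R,4S)
Conditions: DDQ, 2-ethoxyethanol, CH2Cl2, rt
Reagents that add atoms: 2-ethoxyethanol, CCOCCO
Why: Oxidative benzylic functionalisation: DDQ removes hydride from C4, and the cation, stabilised by O1, O5 and O7, is trapped by the alcohol trans to the C3 benzyloxy group, which sets C4 as 4β.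

Step 4
Reactants: 4 4β-(2-ethoxyethoxy)-penta-O-benzylepicatechin
Product: 5 8-iodo-4β-(2-ethoxyethoxy)-penta-O-benzylepicatechin
Conditions: N-iodosuccinimide, CH2Cl2, 0 °C, dark
Reagents that add atoms: N-iodosuccinimide, O=C1CCC(=O)N1I
Why: Electrophilic aromatic iodination at C8, the more accessible of the two free ring A carbons (between O1 and the 7-benzyloxy group); the iodine lowers the nucleophilicity of this ring and is the later formyl handle.

Step 5
Reactants: 3 penta-O-benzyl-(−)-epicatechin
Product: 6 8-bromo-penta-O-benzylepicatechin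
Conditions: N-bromosuccinimide, CH2Cl2, −78 °C to 0 °C
Reagents that add atoms: N-bromosuccinimide, O=C1CCC(=O)N1Br
Why: Electrophilic aromatic bromination, selective for C8 as in step 4; the bromine blocks C8 so that only C6 of unit D can act as nucleophile.

Step 6
Reactants: 5 8-iodo-4β-(2-ethoxyethoxy)-penta-O-benzylepicatechin; 6 8-bromo-penta-O-benzylepicatechin (3 equiv)
Product: 7 C–D dimer 8-iodo-penta-O-benzylepicatechin-(4β→6)-8-bromo-penta-O-benzylepicatechin
Conditions: BF3·OEt2, CH2Cl2, −78 °C to −30 °C, slow addition of 5 to 6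
Reagents that add atoms: none
Why: Friedel–Crafts alkylation by a flavan-4-yl cation: BF3 ionises the C4 ether of 5 and C6 of 6, its only free ring A carbon, attacks trans to the C3 benzyloxy group, which sets C4 of unit C as 4β. Excess 6 and slow addition hold back self-alkylation of 5 and over-alkylation of 7.

Step 7
Reactants: 7 C–D dimer with iodine on C8 of unit C
Product: 9 8-formyl-penta-O-benzylepicatechin-(4β→6)-8-bromo-penta-O-benzylepicatechin, via arylmagnesium chloride 8 (not isolated)
Conditions: iPrMgCl·LiCl, THF, −20 °C; DMF, −20 °C to 0 °C; aq NH4Cl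
Reagents that add atoms: N,N-dimethylformamide, CN(C)C=O (formyl group of 9); isopropylmagnesium chloride–lithium chloride, CC(C)[Mg]Cl.[Li+].[Cl-] (MgCl of intermediate 8 only)
Why: Iodine–magnesium exchange is much faster for the aryl iodide than for the aryl bromide, so the bromine on unit D stays; Bouveault formylation of the arylmagnesium species with DMF gives the aldehyde on C8 of unit C.

Step 8
Reactants: 9 8-formyl C–D dimer; 10 4'-(benzyloxy)acetophenone
Product: 11 (E)-1-(4-benzyloxyphenyl)-3-(C8 of unit C of the C–D dimer)prop-2-en-1-one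
Conditions: KOH, THF–EtOH, rt to 40 °C
Reagents that add atoms: none
Why: Claisen–Schmidt condensation: the enolate of 10 adds to the non-enolisable aldehyde and E1cB dehydration gives the (E)-enone; benzyl ethers, the aryl bromide and the interflavan bond are stable to hydroxide.

Step 9
Reactants: 11 (E)-enone
Product: 12 (2R,3S)-trans-2,3-epoxy ketone of 11
Conditions: poly-L-leucine, urea–H2O2, DBU, THF, rt
Reagents that add atoms: urea–hydrogen peroxide, OO.NC(N)=O (one oxygen)
Why: Juliá–Colonna epoxidation: hydroperoxide adds to the β-carbon inside the helical peptide and the enolate closes the oxirane; poly-L-leucine delivers the (2R,3S) trans-epoxy ketone, which sets C3 and the provisional C4 of unit A. The basic, water-free medium spares the acid-labile benzylic oxirane.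

Step 10
Reactants: 12 (2R,3S)-epoxy ketone
Product: 13 (1S,2S,3S)-1-(4-benzyloxyphenyl)-3-(C8 of unit C of the C–D dimer)-2,3-epoxypropan-1-ol (erythro)
Conditions: Zn(BH4)2, Et2O–THF, −30 °C; pH 7 phosphate buffer
Reagents that add atoms: none
Why: Chelation-controlled reduction: zinc bridges the carbonyl and oxirane oxygens and hydride arrives on the face away from the oxirane carbon C3, giving the erythro (1S) carbinol. The letter at C2 changes from R to S only through CIP priority.

Step 11
Reactants: 4 4β-(2-ethoxyethoxy)-penta-O-benzylepicatechin; 14 phloroglucinol (6 equiv)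
Product: 15 4β-(2,4,6-trihydroxyphenyl)-penta-O-benzylepicatechin
Conditions: BF3·OEt2, THF–CH2Cl2, −20 °C to 0 °C
Reagents that add atoms: none
Why: Friedel–Crafts alkylation by the flavan-4-yl cation, trans to the C3 benzyloxy group (4β). The three ring carbons of phloroglucinol are identical, so no regiochemical question arises, and its excess and high nucleophilicity outrun self-alkylation of 4.

Step 12
Reactants: 15 4β-(2,4,6-trihydroxyphenyl)-penta-O-benzylepicatechin
Product: 16 4β-[2,6-dihydroxy-4-(triisopropylsilyloxy)phenyl]-penta-O-benzylepicatechin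
Conditions: iPr3SiCl (1.05 equiv), imidazole, DMF, −20 °C to 0 °C
Reagents that add atoms: triisopropylsilyl chloride, CC(C)[Si](Cl)(C(C)C)C(C)C
Why: Sterically controlled silylation: the hydroxyl para to the flavanyl group has two free ortho positions, while the other two are shielded by the flavan and hydrogen-bonded to its 3- and 5-benzyloxy oxygens.

Step 13
Reactants: 16 mono-silyl ether
Product: 17 4β-[2,6-bis(benzyloxy)-4-(triisopropylsilyloxy)phenyl]-penta-O-benzylepicatechin
Conditions: BnBr, K2CO3, DMF, rt
Reagents that add atoms: benzyl bromide, BrCc1ccccc1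
Why: Williamson etherification of the two remaining phenols; an aryl triisopropylsilyl ether withstands anhydrous carbonate at room temperature.

Step 14
Reactants: 17 silyl ether
Product: 18 4β-[2,6-bis(benzyloxy)-4-hydroxyphenyl]-penta-O-benzylepicatechin (3,5-bis(benzyloxy)phenol carrying unit B at C4)
Conditions: Bu4NF, AcOH, THF, 0 °C
Reagents that add atoms: none
Why: Fluoride-induced cleavage of the aryl silyl ether; acetic acid buffering keeps the phenoxide from air oxidation, and the benzyl ethers are inert.

Step 15
Reactants: 13 (1S,2S,3S)-epoxy alcohol; 18 phenol carrying unit B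
Product: 19 (1R,2R,3S)-epoxy aryl ether (O1–C2 ether between 18 and the C8-oxiranyl C–D dimer)
Conditions: PPh3, DIAD, toluene, 0 °C; rapid filtration through Et3N-treated silica, used at once
Reagents that add atoms: none
Why: Mitsunobu etherification: the phenoxide displaces the oxyphosphonium group at C1 (future C2 of unit A) with inversion, (1S) to (1R), giving the threo ether that becomes 2,3-cis. The electron-withdrawing oxirane next to the carbinol and the non-polar solvent disfavour ionisation; the letter at C2 changes only through CIP priority.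

Step 16
Reactants: 19 (1R,2R,3S)-epoxy aryl ether
Product: 20 octadeca-O-benzyl tetramer (bromine on C8 of unit D; 3-OH of unit A free)
Conditions: BF3·OEt2 (0.3 equiv), CH2Cl2 (0.005 M), −78 °C; Et3N quench
Reagents that add atoms: none
Why: BF3 binds the oxirane oxygen and the C4–O bond, benzylic to the 2,4,6-trioxygenated ring of unit C, lengthens; one of the two equivalent ortho carbons of the aryl ether attacks C4 opposite to the leaving oxygen and the arenium ion loses a proton, which is the known intramolecular Friedel–Crafts epoxy-arene cyclisation of aryl ethers of 3-aryl-2,3-epoxy alcohols to trans-4-arylchroman-3-ols. Ring C of unit A closes in the 6-endo mode (attack at the distal oxirane carbon); the 5-exo closure at C3 would give a dihydrobenzofuran and does not compete because C3 is not benzylic. The new stereocentre C4 is controlled by C3: inversion at C4 of the trans-oxirane puts the unit C aryl group trans to the C3 hydroxyl (4β). C2 and C3 are not touched, so the 2,3-cis relation from steps 9, 10 and 15 is kept. The step needs chemoselectivity against hydride shift from C3 and against intermolecular alkylation of the free ring A of unit B; low temperature, sub-stoichiometric Lewis acid and high dilution are there to secure it, and the existing interflavan bonds should not ionise at −78 °C. No regiochemical choice arises because unit B sits para to the ether oxygen.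

Step 17
Reactants: 20 octadeca-O-benzyl tetramer
Product: 21 epicatechin-(4β→6)-epiafzelechin-(4β→8)-epicatechin-(4β→6)-epicatechin (CNP0103636.1)
Conditions: H2 (1 atm), Pd(OH)2/C, Et3N (2 equiv), THF–MeOH–H2O, rt; Sephadex LH-20
Reagents that add atoms: none
Why: Catalytic hydrogenolysis removes the eighteen benzyl ethers and the aryl bromine in one operation; the amine takes up HBr so that the acid-labile interflavan bonds stay intact, and no stereocentre is involved.

## Compound list

1 | (−)-epicatechin (2R,3R) | Oc1cc(O)c2C[C@@H](O)[C@@H](c3ccc(O)c(O)c3)Oc2c1 | starting material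
2 | 5,7,3',4'-tetra-O-benzyl-(−)-epicatechin | C(c9ccccc9)Oc1cc(OCc9ccccc9)c2C[C@@H](O)[C@@H](c3ccc(OCc9ccccc9)c(OCc9ccccc9)c3)Oc2c1 | intermediate
3 | 3,5,7,3',4'-penta-O-benzyl-(−)-epicatechin | C(c9ccccc9)Oc1cc(OCc9ccccc9)c2C[C@@H](OCc9ccccc9)[C@@H](c3ccc(OCc9ccccc9)c(OCc9ccccc9)c3)Oc2c1 | intermediate
4 | 4β-(2-ethoxyethoxy)-penta-O-benzylepicatechin (2R,3R,4S) | CCOCCO[C@H]1c2c(OCc9ccccc9)cc(OCc9ccccc9)cc2O[C@H](c2ccc(OCc9ccccc9)c(OCc9ccccc9)c2)[C@@H]1OCc9ccccc9 | intermediate
5 | 8-iodo-4β-(2-ethoxyethoxy)-penta-O-benzylepicatechin | CCOCCO[C@H]1c2c(OCc9ccccc9)cc(OCc9ccccc9)c(I)c2O[C@H](c2ccc(OCc9ccccc9)c(OCc9ccccc9)c2)[C@@H]1OCc9ccccc9 | intermediate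
6 | 8-bromo-penta-O-benzylepicatechin | C(c9ccccc9)Oc1cc(OCc9ccccc9)c2C[C@@H](OCc9ccccc9)[C@@H](c3ccc(OCc9ccccc9)c(OCc9ccccc9)c3)Oc2c1Br | intermediate
7 | C–D dimer, 8-iodo-penta-O-benzylepicatechin-(4β→6)-8-bromo-penta-O-benzylepicatechin | Ic3c(OCc9ccccc9)cc(OCc9ccccc9)c4c3O[C@H](c3ccc(OCc9ccccc9)c(OCc9ccccc9)c3)[C@H](OCc9ccccc9)[C@H]4c3c(OCc9ccccc9)c(Br)c4c(c3OCc9ccccc9)C[C@@H](OCc9ccccc9)[C@@H](c3ccc(OCc9ccccc9)c(OCc9ccccc9)c3)O4 | intermediate
8 | arylmagnesium chloride of the C–D dimer (MgCl on C8 of unit C) | Cl[Mg]c3c(OCc9ccccc9)cc(OCc9ccccc9)c4c3O[C@H](c3ccc(OCc9ccccc9)c(OCc9ccccc9)c3)[C@H](OCc9ccccc9)[C@H]4c3c(OCc9ccccc9)c(Br)c4c(c3OCc9ccccc9)C[C@@H](OCc9ccccc9)[C@@H](c3ccc(OCc9ccccc9)c(OCc9ccccc9)c3)O4 | intermediate (not isolated)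
9 | 8-formyl-penta-O-benzylepicatechin-(4β→6)-8-bromo-penta-O-benzylepicatechin | O=Cc3c(OCc9ccccc9)cc(OCc9ccccc9)c4c3O[C@H](c3ccc(OCc9ccccc9)c(OCc9ccccc9)c3)[C@H](OCc9ccccc9)[C@H]4c3c(OCc9ccccc9)c(Br)c4c(c3OCc9ccccc9)C[C@@H](OCc9ccccc9)[C@@H](c3ccc(OCc9ccccc9)c(OCc9ccccc9)c3)O4 | intermediate
10 | 4'-(benzyloxy)acetophenone | CC(=O)c1ccc(OCc2ccccc2)cc1 | starting material
11 | (E)-enone, 1-(4-benzyloxyphenyl)-3-(C8 of unit C of the C–D dimer)prop-2-en-1-one | C(c9ccccc9)Oc1ccc(cc1)C(=O)/C=C/c3c(OCc9ccccc9)cc(OCc9ccccc9)c4c3O[C@H](c3ccc(OCc9ccccc9)c(OCc9ccccc9)c3)[C@H](OCc9ccccc9)[C@H]4c3c(OCc9ccccc9)c(Br)c4c(c3OCc9ccccc9)C[C@@H](OCc9ccccc9)[C@@H](c3ccc(OCc9ccccc9)c(OCc9ccccc9)c3)O4 | intermediate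
12 | (2R,3S)-trans-2,3-epoxy ketone of 11 | C(c9ccccc9)Oc1ccc(cc1)C(=O)[C@@H]1O[C@H]1c3c(OCc9ccccc9)cc(OCc9ccccc9)c4c3O[C@H](c3ccc(OCc9ccccc9)c(OCc9ccccc9)c3)[C@H](OCc9ccccc9)[C@H]4c3c(OCc9ccccc9)c(Br)c4c(c3OCc9ccccc9)C[C@@H](OCc9ccccc9)[C@@H](c3ccc(OCc9ccccc9)c(OCc9ccccc9)c3)O4 | intermediate
13 | (1S,2S,3S)-erythro epoxy alcohol | C(c9ccccc9)Oc1ccc(cc1)[C@H](O)[C@@H]1O[C@H]1c3c(OCc9ccccc9)cc(OCc9ccccc9)c4c3O[C@H](c3ccc(OCc9ccccc9)c(OCc9ccccc9)c3)[C@H](OCc9ccccc9)[C@H]4c3c(OCc9ccccc9)c(Br)c4c(c3OCc9ccccc9)C[C@@H](OCc9ccccc9)[C@@H](c3ccc(OCc9ccccc9)c(OCc9ccccc9)c3)O4 | intermediate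
14 | phloroglucinol | Oc1cc(O)cc(O)c1 | starting material
15 | 4β-(2,4,6-trihydroxyphenyl)-penta-O-benzylepicatechin | Oc1cc(O)c([C@H]4c5c(OCc9ccccc9)cc(OCc9ccccc9)cc5O[C@H](c5ccc(OCc9ccccc9)c(OCc9ccccc9)c5)[C@@H]4OCc9ccccc9)c(O)c1 | intermediate
16 | 4β-[2,6-dihydroxy-4-(triisopropylsilyloxy)phenyl]-penta-O-benzylepicatechin | CC(C)[Si](C(C)C)(C(C)C)Oc1cc(O)c([C@H]4c5c(OCc9ccccc9)cc(OCc9ccccc9)cc5O[C@H](c5ccc(OCc9ccccc9)c(OCc9ccccc9)c5)[C@@H]4OCc9ccccc9)c(O)c1 | intermediate
17 | 4β-[2,6-bis(benzyloxy)-4-(triisopropylsilyloxy)phenyl]-penta-O-benzylepicatechin | CC(C)[Si](C(C)C)(C(C)C)Oc1cc(OCc9ccccc9)c([C@H]4c5c(OCc9ccccc9)cc(OCc9ccccc9)cc5O[C@H](c5ccc(OCc9ccccc9)c(OCc9ccccc9)c5)[C@@H]4OCc9ccccc9)c(OCc9ccccc9)c1 | intermediate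
18 | 4β-[2,6-bis(benzyloxy)-4-hydroxyphenyl]-penta-O-benzylepicatechin | Oc1cc(OCc9ccccc9)c([C@H]4c5c(OCc9ccccc9)cc(OCc9ccccc9)cc5O[C@H](c5ccc(OCc9ccccc9)c(OCc9ccccc9)c5)[C@@H]4OCc9ccccc9)c(OCc9ccccc9)c1 | intermediate
19 | (1R,2R,3S)-epoxy aryl ether, key-step precursor | C(c9ccccc9)Oc1ccc(cc1)[C@@H](Oc1cc(OCc9ccccc9)c([C@H]4c5c(OCc9ccccc9)cc(OCc9ccccc9)cc5O[C@H](c5ccc(OCc9ccccc9)c(OCc9ccccc9)c5)[C@@H]4OCc9ccccc9)c(OCc9ccccc9)c1)[C@@H]1O[C@H]1c3c(OCc9ccccc9)cc(OCc9ccccc9)c4c3O[C@H](c3ccc(OCc9ccccc9)c(OCc9ccccc9)c3)[C@H](OCc9ccccc9)[C@H]4c3c(OCc9ccccc9)c(Br)c4c(c3OCc9ccccc9)C[C@@H](OCc9ccccc9)[C@@H](c3ccc(OCc9ccccc9)c(OCc9ccccc9)c3)O4 | intermediate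
20 | octadeca-O-benzyl tetramer, bromine on C8 of unit D, 3-OH of unit A free | C(c9ccccc9)Oc1ccc([C@H]2Oc3cc(OCc9ccccc9)c([C@H]4c5c(OCc9ccccc9)cc(OCc9ccccc9)cc5O[C@H](c5ccc(OCc9ccccc9)c(OCc9ccccc9)c5)[C@@H]4OCc9ccccc9)c(OCc9ccccc9)c3[C@H](c3c(OCc9ccccc9)cc(OCc9ccccc9)c4c3O[C@H](c3ccc(OCc9ccccc9)c(OCc9ccccc9)c3)[C@H](OCc9ccccc9)[C@H]4c3c(OCc9ccccc9)c(Br)c4c(c3OCc9ccccc9)C[C@@H](OCc9ccccc9)[C@@H](c3ccc(OCc9ccccc9)c(OCc9ccccc9)c3)O4)[C@H]2O)cc1 | intermediate
21 | epicatechin-(4β→6)-epiafzelechin-(4β→8)-epicatechin-(4β→6)-epicatechin | Oc1ccc([C@H]2Oc3cc(O)c([C@H]4c5c(O)cc(O)cc5O[C@H](c5ccc(O)c(O)c5)[C@@H]4O)c(O)c3[C@H](c3c(O)cc(O)c4c3O[C@H](c3ccc(O)c(O)c3)[C@H](O)[C@H]4c3c(O)cc4c(c3O)C[C@@H](O)[C@@H](c3ccc(O)c(O)c3)O4)[C@H]2O)cc1 | target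

## Step count and risks

Total: 17 steps. Longest linear sequence: 12 steps (1, 2, 3, 4, 5, 7, 9, 11, 12, 13, 19, 20, 21 through steps 1, 2, 3, 4, 6, 7, 8, 9, 10, 15, 16, 17).

**Step 16 (key step).** The likely failure is hydride migration from C3 to the ionised C4, which would give a benzyl ketone instead of ring closure; the C3 oxygen bound to boron pushes this shift. Capture of the cation by the free ring A of unit B of a second molecule is the second risk. The fallback sets out from 19. The oxirane is opened at C4 with 4‑methylbenzenethiol (CH2Cl2, −40 °C), giving the hydroxy sulfide F1. The soft leaving group is then activated with AgOSO2CF3 and 2,6‑di‑tert‑butyl‑4‑methylpyridine. This generates the C4 cation without a Lewis acid on the C3 oxygen, so the same ortho carbon closes ring C, leaving unit C trans to the free C3 hydroxyl. The fallback comes back to the route at 20.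

**Step 15.** The likely failure is opening of the trioxygenated benzylic oxirane by the acidic phenol or the oxyphosphonium intermediate; partial ionisation at the 4‑benzyloxybenzylic carbinol, with loss of clean inversion, is the second risk. The fallback reverses the order of the two ring C bonds and sets out from 13 and 18. Catalytic BF3·OEt2 at −78 °C lets the ortho carbon of the free phenol 18 open the oxirane of 13 at C4 with inversion, giving the triol F3. A Mitsunobu cyclo‑etherification (PPh3, DIAD) then lets the phenol oxygen displace the benzylic C2 hydroxyl with inversion. It comes back at 20, passing over 19.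

**Step 9.** The likely failure is slow or unselective hydroperoxide addition, because the β‑carbon carries a bulky, electron‑rich 2,6‑dioxygenated aryl group that may not fit the peptide catalyst. The fallback sets out from 11. (S)‑2‑methyl‑CBS‑oxazaborolidine with catecholborane reduces the ketone, the 4‑benzyloxyphenyl group acting as the large substituent, to the (R)‑allylic alcohol F2. Ti(OiPr)4, L‑(+)‑diisopropyl tartrate and tBuOOH with 4 Å sieves at −25 °C then epoxidise the matched face, and any (S)‑carbinol reacts slowly and is left behind. It comes back at 13. Its own weak point is the contact of the oxirane with the titanium alkoxide, which is why it is the reserve.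

**Step 6.** The likely failure is oligomer formation, because C6 of bromo‑capped 6 is only about as nucleophilic as C6 of the electrophile and of the product. The fallback sets out from 5. Iodine–magnesium exchange and DMF give 8‑formyl‑4β‑(2‑ethoxyethoxy)‑penta‑O‑benzylepicatechin F4, whose aldehyde withdraws density from all three ring A oxygens and shuts off self‑alkylation. Coupling of F4 with 6 under Me3SiOSO2CF3 (CH2Cl2, −40 °C to 0 °C) then gives the dimer directly. It comes back at 9, passing over 7.

**Step 12.** The likely failure is incomplete discrimination between the para hydroxyl and the two ortho hydroxyls, which would carry regioisomers forward to a 4→8 B–A junction. The fallback enforces the regiochemistry with blocking atoms and sets out from 5. Purchased 3,5‑bis(benzyloxy)phenol F5 is brominated at both carbons ortho to the hydroxyl (N‑bromosuccinimide, catalytic iPr2NH, CH2Cl2) to give 2,6‑dibromo‑3,5‑bis(benzyloxy)phenol F6. Its only free carbon is alkylated by 5 under BF3·OEt2 to give the trihalide F7. Halogen–lithium exchange with excess n‑BuLi (THF, −78 °C) and a methanol quench then removes the iodine and both bromines. It comes back at 18.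

## Further compounds

F1 | step 16 | hydroxy sulfide from 19: C4 bears 4-methylphenylthio (anti opening), C3 hydroxyl free | C(c9ccccc9)Oc1ccc(cc1)[C@@H](Oc1cc(OCc9ccccc9)c([C@H]4c5c(OCc9ccccc9)cc(OCc9ccccc9)cc5O[C@H](c5ccc(OCc9ccccc9)c(OCc9ccccc9)c5)[C@@H]4OCc9ccccc9)c(OCc9ccccc9)c1)[C@H](O)[C@H](Sc1ccc(C)cc1)c3c(OCc9ccccc9)cc(OCc9ccccc9)c4c3O[C@H](c3ccc(OCc9ccccc9)c(OCc9ccccc9)c3)[C@H](OCc9ccccc9)[C@H]4c3c(OCc9ccccc9)c(Br)c4c(c3OCc9ccccc9)C[C@@H](OCc9ccccc9)[C@@H](c3ccc(OCc9ccccc9)c(OCc9ccccc9)c3)O4
F2 | step 9 | (R,E)-allylic alcohol from 11 | C(c9ccccc9)Oc1ccc(cc1)[C@H](O)/C=C/c3c(OCc9ccccc9)cc(OCc9ccccc9)c4c3O[C@H](c3ccc(OCc9ccccc9)c(OCc9ccccc9)c3)[C@H](OCc9ccccc9)[C@H]4c3c(OCc9ccccc9)c(Br)c4c(c3OCc9ccccc9)C[C@@H](OCc9ccccc9)[C@@H](c3ccc(OCc9ccccc9)c(OCc9ccccc9)c3)O4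
F3 | step 15 | triol from C-alkylation of phenol 18 by epoxy alcohol 13 (C1 and C2 hydroxyls, free phenol, C3 diarylmethine) | C(c9ccccc9)Oc1ccc(cc1)[C@H](O)[C@H](O)[C@H](c1c(O)cc(OCc9ccccc9)c([C@H]4c5c(OCc9ccccc9)cc(OCc9ccccc9)cc5O[C@H](c5ccc(OCc9ccccc9)c(OCc9ccccc9)c5)[C@@H]4OCc9ccccc9)c1OCc9ccccc9)c3c(OCc9ccccc9)cc(OCc9ccccc9)c4c3O[C@H](c3ccc(OCc9ccccc9)c(OCc9ccccc9)c3)[C@H](OCc9ccccc9)[C@H]4c3c(OCc9ccccc9)c(Br)c4c(c3OCc9ccccc9)C[C@@H](OCc9ccccc9)[C@@H](c3ccc(OCc9ccccc9)c(OCc9ccccc9)c3)O4
F4 | step 6 | 8-formyl-4β-(2-ethoxyethoxy)-penta-O-benzylepicatechin | CCOCCO[C@H]1c2c(OCc9ccccc9)cc(OCc9ccccc9)c(C=O)c2O[C@H](c2ccc(OCc9ccccc9)c(OCc9ccccc9)c2)[C@@H]1OCc9ccccc9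
F5 | step 12 | 3,5-bis(benzyloxy)phenol | Oc1cc(OCc2ccccc2)cc(OCc2ccccc2)c1
F6 | step 12 | 2,6-dibromo-3,5-bis(benzyloxy)phenol | Oc1c(Br)c(OCc2ccccc2)cc(OCc2ccccc2)c1Br
F7 | step 12 | 4-(8-iodo-penta-O-benzylepicatechin-4β-yl)-2,6-dibromo-3,5-bis(benzyloxy)phenol | Oc1c(Br)c(OCc9ccccc9)c([C@H]4c5c(OCc9ccccc9)cc(OCc9ccccc9)c(I)c5O[C@H](c5ccc(OCc9ccccc9)c(OCc9ccccc9)c5)[C@@H]4OCc9ccccc9)c(OCc9ccccc9)c1Br
A1 | alternative 1 | octa-O-benzyl epicatechin-(4β→6)-epicatechin with free O5 and O7 on unit D | c3c(OCc9ccccc9)cc(OCc9ccccc9)c4c3O[C@H](c3ccc(OCc9ccccc9)c(OCc9ccccc9)c3)[C@H](OCc9ccccc9)[C@H]4c3c(O)cc4c(c3O)C[C@@H](OCc9ccccc9)[C@@H](c3ccc(OCc9ccccc9)c(OCc9ccccc9)c3)O4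
A2 | alternative 2 | unit-B-substituted 5,7-bis(benzyloxy)-2-(4-benzyloxyphenyl)-2H-chromene (flav-3-ene of unit A) | C(c9ccccc9)Oc1ccc([C@H]2Oc3cc(OCc9ccccc9)c([C@H]4c5c(OCc9ccccc9)cc(OCc9ccccc9)cc5O[C@H](c5ccc(OCc9ccccc9)c(OCc9ccccc9)c5)[C@@H]4OCc9ccccc9)c(OCc9ccccc9)c3C=C2)cc1
A3 | alternative 3 | 5,7-bis(benzyloxy)-4-(8-bromo-penta-O-benzylepicatechin-6-yl)chroman-2-ol (lactol, one anomer) | O[C@H]1C[C@@H](c3c(OCc9ccccc9)c(Br)c4c(c3OCc9ccccc9)C[C@@H](OCc9ccccc9)[C@@H](c3ccc(OCc9ccccc9)c(OCc9ccccc9)c3)O4)c2c(OCc9ccccc9)cc(OCc9ccccc9)cc2O1
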